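**Assumption (remark on the chemistry):** the stereodescriptor of C2 in the target is S, so a ring closure with inversion needs the (R)-carbinol. Compound 13 is not purified and is used as the THF solution in which it forms.

## Structural features

Kazinol A is a 2-arylchroman (flavan). Ring A, a benzene bearing the 7-hydroxyl, is fused through C4a and C8a to the dihydropyran ring C (O1, C2, C3, C4), and C2 carries ring B through C1'. Ring B is a pentasubstituted catechol with hydroxyls at C3' and C4' and 3-methylbut-2-enyl (prenyl) groups at C2' and C5', so C1' lies between the free C6'–H and a prenyl-bearing carbon. C2 is the only stereocentre: (S), benzylic, oxygen-bearing, para to the C4' oxygen and without a stereogenic neighbour, so its configuration has to come from a reagent. The fragile parts are the catechol (oxidation to the ortho-quinone), the two prenyl alkenes, each ortho to a phenol (acid closes them to 2,2-dimethylchromans, hydrogenation saturates them, electrophiles add to them), and the C2–O1 bond, which can ionise towards a quinone-methide-like cation and lose configuration. The real difficulty is therefore to join the crowded C1' to C2 and to fix C2 with both prenyl groups in place, using no hydrogenation, strong acid or free electrophile afterwards. The key step exploits the fact that C2 is one oxygenated carbon flanked by C1' of ring B and by the C3–C4 chain to C4a of ring A: at the ketone level it is a carbonyl carbon between an aryl and a primary alkyl group, which a carbonylative three-component coupling builds from carbon monoxide.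

## Logic of the disconnections

**18 to 17.** The three phenolic O–CH2OCH3 bonds are cut last. The phenols must stay masked through organolithium, palladium, borane and Mitsunobu chemistry, and one acetal type allows one final operation. The demand on the forward step is acid mild enough to spare the ortho-prenylphenol units and the C2–O1 bond.

**17 to 16.** The O1–C2 bond of ring C is cut. Closing the ring by C–O formation at C2 lets the stereocentre be prepared on an open-chain carbinol, and 16 is an acyclic 1,3-diarylpropanol. The forward closure must be a clean SN2 displacement with inversion, so 16 must be R and the activated alcohol must not ionise.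

**16 to 15 to 14.** The O–Si bond and then the C2–H bond are cut. At the ketone level C2 is not stereogenic, so 14 has no stereocentre at all. The forward reduction needs reagent-controlled facial selectivity on an ortho-substituted aryl ketone and a hydride source that spares the prenyl alkenes; the silyl ether must come off without touching the acetals.

**14 to 7, 12 and 13.** The C1'–C2 and C2–C3 bonds are cut together, so C2 becomes the one-carbon unit 12. This splits the molecule into two fragments of similar size, each ring already carrying all its substituents. The forward step must insert 12 before the alkyl group is transferred, must transfer only the primary alkyl group of 13, and must leave the prenyl groups of 7 as spectators.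

**13 to 11 to 10 to 9 to 8.** The C3–B bond is cut (hydroboration), then the C3=C4 bond (methylenation), then the O–Si and O–CH2 bonds. Compound 8 already holds both ring A oxygens and C4. The forward demands are anti-Markovnikov hydroboration and etherification of the 4-hydroxyl before silylation of the hydrogen-bonded 2-hydroxyl.

**7 to 5 (through 6).** The C–I bond is traced to a C–Br bond by halogen–lithium exchange. The bromide survives heat, base and metathesis, while the iodide is needed for oxidative addition at a hindered carbon under CO. The exchange must outrun deprotonation of the benzylic-allylic CH2 groups, and the iodine source must not attack the alkenes.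

**5 to 4.** The two trisubstituted C=C bonds of the prenyl groups are cut by cross-metathesis logic. Allyl groups are placed on a catechol more safely than prenyl groups. The forward step must exchange both termini without moving the double bonds into conjugation.

**4 to 3 to 2 to 1.** The two acetal O–C bonds are cut, then the two aryl–CH2 bonds (C2'–CH2 and C5'–CH2) are returned to the oxygens, then the O–allyl bonds are cut. In 2 each oxygen has one free ortho carbon only, so the catechol and the bromine of 1 dictate the substitution pattern of ring B. The forward double rearrangement needs heat that the C–Br bond must tolerate.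

## Other disconnections considered

**Alternative 1:** The cut is in ring C, at C4–C4a and O1–C2.
- Forward key step: resorcinol A1 and 1-[3,4-bis(benzyloxy)phenyl]prop-2-yn-1-one A2 would condense in HPF6/acetic acid. C4 of A1 adds to the alkyne terminus and the neighbouring hydroxyl closes on the ketone with loss of water, giving the flavylium salt A3. An enantioselective hydrogenation of the pyrylium ring would then create C2.
- In favour: the whole C6–C3–C6 skeleton and ring C arise in one step from very simple partners, no ring A oxygen needs differentiating, and C2 is made without substitution at the benzylic carbon.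
- Against: A3 has no prenyl groups and cannot carry them, because the condensation acid would close an ortho-prenylphenol to a chroman and the hydrogenation would saturate the side chains. Both prenyl groups must then be added after the reduction, in effect by the chemistry of Alternative 3, once the benzyl ethers are removed. Enantioselective reduction of a cationic 2-arylbenzopyrylium without hydrogenolysis of the benzylic C2–O1 bond is a less secure basis than reduction of an aryl ketone.
- Comparison: on structure, the alternative reaches the flavan core faster and is the better plan on that count. On mechanism, it replaces palladium acyl chemistry and toxic CO by Brønsted-acid arylation, which is simpler to run (again its advantage), but it is incompatible with the prenylated ring B that the chosen key step tolerates. On step economy, the saving in the core is spent on late prenylation, so the totals should be similar, with the uncertain steps late instead of early.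

**Alternative 2:** The cut is in ring B, at C1'–C2' and C5'–C6'.
- Forward key step: the symmetric diene (5Z,7Z)-6,7-bis(tert-butyldimethylsilyloxy)-2,11-dimethyldodeca-2,5,7,10-tetraene A4 would add to the terminal ynone 5-[2-bromo-4-(tert-butyldimethylsilyloxy)phenyl]pent-1-yn-3-one A5 in a [4+2] cycloaddition, and DDQ in the same flask would aromatise the adduct to the ketone A6.
- In favour: ring B is made with all five substituents placed in one operation, and the symmetry of A4 removes any regiochemical question. A6 is an aryl ketone at the same oxidation level as 14, so the two plans are equal from there to the carbinol. The ring A bromide allows C–O ring closure with retention at C2, and silyl-only protection ends with fluoride instead of acid; on both points the alternative is the better plan.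
- Against: A4 needs a 1,2-diketone with two prenyl-bearing chains and a geometry-controlled double enol silylation, and it is sensitive to hydrolysis. A5 is a reactive Michael acceptor. The oxidant must dehydrogenate the cyclohexadiene without attacking the prenyl groups or the silyl enol ethers.
- Comparison: on structure, it builds a ring and two C–C bonds in the key step, against two C–C bonds and no ring in the chosen plan. On mechanism, a thermal pericyclic step needs neither CO nor palladium, which is an advantage. On step economy, making A4 and A5 should cost more steps than making 7 and 11 from commercial arenes, so the chosen plan should be shorter overall.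

**Alternative 3:** The cut is at the two aryl–CH2 bonds of the prenyl groups, made last.
- Forward key step: the bis(1,1-dimethylallyl) ether A7 of the (S)-flavan catechol would undergo two aromatic Claisen rearrangements, thermally or with Eu(fod)3, to give kazinol A 7-silyl ether A8.
- In favour: every earlier step is free of prenyl alkenes, so hydrogenation and acid are allowed, and the asymmetric step acts on an unhindered substrate. Each ether oxygen of A7 has one free ortho carbon (C2' and C5'), so the pattern is programmed in the same way as in compound 2; on this point the plans are equal.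
- Against: the shift to C2' enters a position flanked by the flavan ring, so para migration to C6' and loss of the tertiary allyl group as a diene become competitive. The free C4' hydroxyl appears while the mixture is hot, next to the benzylic C2–O1 bond, which invites ring opening and loss of configuration. All of this happens on late material, and two tertiary ethers must first be placed on neighbouring catechol oxygens.
- Comparison: on structure, the alternative needs fewer protecting groups on ring B and is the better plan there. On mechanism, both plans use the same sigmatropic logic, but the chosen plan runs it at the start on a cheap bromocatechol with simple allyl groups. On step economy, the alternative could be shorter, at the price of placing its least predictable step at the end.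

Key step: step 9

## Route

Step 1
Reactants: 1 4-bromobenzene-1,2-diol (4-bromocatechol)
Product: 2 4-bromo-1,2-bis(prop-2-enyloxy)benzene
Conditions: allyl bromide, K2CO3, acetone, reflux, under N2
Reagents that add atoms: allyl bromide, C=CCBr
Why: Williamson O-allylation of both catechol hydroxyls; the aryl bromide is inert to K2CO3, and exclusion of air keeps the catecholate from oxidising.

Step 2
Reactants: 2 4-bromo-1,2-bis(prop-2-enyloxy)benzene
Product: 3 4-bromo-3,6-di(prop-2-enyl)benzene-1,2-diol
Conditions: N,N-diethylaniline, 190 °C, argon
Reagents that add atoms: none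
Why: Two successive aromatic Claisen rearrangements ([3,3] shift, then tautomerisation); each ether oxygen has one free ortho carbon only (C6 for O1, C3 for O2), so the allyl groups end up on either side of the catechol and the bromine marks the future C1'.

Step 3
Reactants: 3 4-bromo-3,6-di(prop-2-enyl)benzene-1,2-diol
Product: 4 1-bromo-3,4-bis(methoxymethoxy)-2,5-di(prop-2-enyl)benzene
Conditions: MOMCl, i-Pr2NEt, CH2Cl2, 0 °C to rt
Reagents that add atoms: chloromethyl methyl ether (MOMCl), COCCl
Why: Acetal (MOM ether) protection removes the acidic, oxidisable catechol; MOM ethers should withstand ruthenium carbenes, butyllithium, phosphate base, borane, fluoride and Mitsunobu reagents.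

Step 4
Reactants: 4 1-bromo-3,4-bis(methoxymethoxy)-2,5-di(prop-2-enyl)benzene
Product: 5 1-bromo-3,4-bis(methoxymethoxy)-2,5-bis(3-methylbut-2-enyl)benzene
Conditions: second-generation Grubbs catalyst (5 mol %), 2-methylbut-2-ene (large excess), CH2Cl2, rt
Reagents that add atoms: 2-methylbut-2-ene, CC=C(C)C
Why: Olefin cross-metathesis of each terminal allyl alkene with the trisubstituted partner in excess turns allyl into prenyl and releases propene; the two allyl groups are para to each other, so no ring-closing pathway exists.

Step 5
Reactants: 5 1-bromo-3,4-bis(methoxymethoxy)-2,5-bis(3-methylbut-2-enyl)benzene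
Product: 7 1-iodo-3,4-bis(methoxymethoxy)-2,5-bis(3-methylbut-2-enyl)benzene, via aryllithium 6 (not isolated)
Conditions: n-BuLi, THF, –78 °C; then ICH2CH2I, –78 °C to rt
Reagents that add atoms: 1,2-diiodoethane, ICCI
Why: Bromine–lithium exchange at –78 °C should be faster than deprotonation of the benzylic-allylic CH2 groups, and no hydrogen lies ortho to an OMOM group; iodine transfer from 1,2-diiodoethane avoids free iodine, which would add to the prenyl alkenes.

Step 6
Reactants: 8 2,4-dihydroxybenzaldehyde
Product: 9 2-hydroxy-4-(methoxymethoxy)benzaldehyde
Conditions: MOMCl (1.05 equiv), K2CO3, acetone, 0 °C to rt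
Reagents that add atoms: chloromethyl methyl ether (MOMCl), COCCl
Why: Selective O-alkylation: the 2-hydroxyl is held in a hydrogen bond to the aldehyde and is the poorer nucleophile, so one equivalent of MOMCl should etherify the 4-hydroxyl.

Step 7
Reactants: 9 2-hydroxy-4-(methoxymethoxy)benzaldehyde
Product: 10 4-(methoxymethoxy)-2-(triisopropylsilyloxy)benzaldehyde
Conditions: TIPSCl, imidazole, DMF, rt
Reagents that add atoms: chlorotriisopropylsilane (TIPSCl), CC(C)[Si](Cl)(C(C)C)C(C)C
Why: Silylation of the remaining phenol; the bulky aryl TIPS ether should resist the ylide, 9-BBN-H, phosphate and borane, and is later removed by fluoride without loss of MOM.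

Step 8
Reactants: 10 4-(methoxymethoxy)-2-(triisopropylsilyloxy)benzaldehyde
Product: 11 1-ethenyl-4-(methoxymethoxy)-2-(triisopropylsilyloxy)benzene
Conditions: Ph3PCH3Br, KOt-Bu, THF, 0 °C to rt
Reagents that add atoms: methyltriphenylphosphonium bromide, C[P+](c1ccccc1)(c1ccccc1)c1ccccc1.[Br-]
Why: Wittig methylenation of the aryl aldehyde by the unstabilised ylide gives the terminal styrene; both ethers are stable to the ylide.

Step 9
Reactants: 11 1-ethenyl-4-(methoxymethoxy)-2-(triisopropylsilyloxy)benzene; 7 1-iodo-3,4-bis(methoxymethoxy)-2,5-bis(3-methylbut-2-enyl)benzene; 12 carbon monoxide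
Product: 14 1-[3,4-bis(methoxymethoxy)-2,5-bis(3-methylbut-2-enyl)phenyl]-3-[4-(methoxymethoxy)-2-(triisopropylsilyloxy)phenyl]propan-1-one, via B-alkyl-9-BBN reagent 13 (not isolated)
Conditions: 11, 9-BBN-H, THF, 0 °C to rt; then 7, 12 (1 atm), PdCl2(PPh3)2 (5 mol %), K3PO4, THF, 50 °C
Reagents that add atoms: none
Why: Hydroboration of 11 with 9-BBN-H places boron on the terminal carbon (anti-Markovnikov) and gives 13, used as formed. PdCl2(PPh3)2 is reduced in the flask to zerovalent palladium, which inserts into the C–I bond of 7; CO 12 inserts into the aryl–palladium bond to give an aroyl complex of divalent palladium, the phosphate-activated borate of 13 transfers its primary alkyl group, and reductive elimination releases 14 with the C1'–C2 and C2–C3 bonds formed around the former CO carbon. The closest known reaction type is the carbonylative Suzuki–Miyaura coupling of B-alkyl-9-BBN reagents with aryl iodides to alkyl aryl ketones. No ring is closed and no stereocentre is formed, so no closure mode or stereocontrol element is involved; C2 remains a carbonyl carbon until step 10. The first selectivity needed is carbonylative over direct coupling: the prenyl group at C2' crowds the aryl–palladium bond, so CO insertion, which relieves the crowding, should be favoured, while alkyl transfer from boron under mild phosphate/PPh3 conditions is slow enough to meet the aroyl complex. The second is chemoselectivity: only the iodide reacts, since the trisubstituted prenyl alkenes are poor partners for acylpalladium insertion and cannot be hydroborated once the styrene has consumed all 9-BBN-H, and only the primary B–CH2 bond is transferred, not the bicyclic secondary B–C bonds. The MOM acetals and the aryl TIPS ether should be inert to anhydrous K3PO4 at 50 °C.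

Step 10
Reactants: 14 1-[3,4-bis(methoxymethoxy)-2,5-bis(3-methylbut-2-enyl)phenyl]-3-[4-(methoxymethoxy)-2-(triisopropylsilyloxy)phenyl]propan-1-one
Product: 15 (1R)-1-[3,4-bis(methoxymethoxy)-2,5-bis(3-methylbut-2-enyl)phenyl]-3-[4-(methoxymethoxy)-2-(triisopropylsilyloxy)phenyl]propan-1-ol
Conditions: (S)-2-methyl-CBS-oxazaborolidine (20 mol %), BH3·SMe2 (0.7 equiv, slow addition), toluene, –20 °C; then MeOH
Reagents that add atoms: none
Why: CBS reduction: the ketone binds to the ring boron with the aryl group as the large substituent, and the nitrogen-bound borane delivers hydride to the Si face, which with the (S)-catalyst should give the (R)-carbinol as for aryl alkyl ketones; low temperature and substoichiometric borane keep the prenyl alkenes from being hydroborated.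

Step 11
Reactants: 15 (1R)-1-[3,4-bis(methoxymethoxy)-2,5-bis(3-methylbut-2-enyl)phenyl]-3-[4-(methoxymethoxy)-2-(triisopropylsilyloxy)phenyl]propan-1-ol
Product: 16 2-{(3R)-3-[3,4-bis(methoxymethoxy)-2,5-bis(3-methylbut-2-enyl)phenyl]-3-hydroxypropyl}-5-(methoxymethoxy)phenol
Conditions: Bu4NF, AcOH (1 equiv each), THF, 0 °C
Reagents that add atoms: none
Why: Fluoride-mediated desilylation of the aryl silyl ether; acetic acid buffers the phenoxide, so the MOM acetals, the prenyl groups and the configured benzylic alcohol should be unaffected.

Step 12
Reactants: 16 2-{(3R)-3-[3,4-bis(methoxymethoxy)-2,5-bis(3-methylbut-2-enyl)phenyl]-3-hydroxypropyl}-5-(methoxymethoxy)phenol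
Product: 17 (2S)-2-[3,4-bis(methoxymethoxy)-2,5-bis(3-methylbut-2-enyl)phenyl]-7-(methoxymethoxy)-3,4-dihydro-2H-chromene
Conditions: PPh3, DIAD, toluene, –20 °C to 0 °C
Reagents that add atoms: none
Why: Intramolecular Mitsunobu etherification: the alcohol is activated as an alkoxyphosphonium ion and displaced by the ortho-phenoxide in a 6-exo-tet SN2 closure with inversion, so the (R)-carbinol should give the (2S)-flavan; low temperature and a non-polar solvent disfavour ionisation of the electron-rich benzylic centre.

Step 13
Reactants: 17 (2S)-2-[3,4-bis(methoxymethoxy)-2,5-bis(3-methylbut-2-enyl)phenyl]-7-(methoxymethoxy)-3,4-dihydro-2H-chromene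
Product: 18 kazinol A, 4-[(2S)-7-hydroxy-3,4-dihydro-2H-chromen-2-yl]-3,6-bis(3-methylbut-2-enyl)benzene-1,2-diol
Conditions: 3 M aq. HCl, MeOH, rt, argon
Reagents that add atoms: none
Why: Acid-catalysed acetal exchange with methanol frees the three phenols as dimethoxymethane; dilute acid at ambient temperature is the usual unmasking of MOM-protected ortho-prenylphenols and should be too mild for chroman formation or opening of the C2–O1 bond, so the (2S) configuration is carried into the target.

## Compound list

1 | 4-bromobenzene-1,2-diol (4-bromocatechol) | Oc1ccc(Br)cc1O | starting material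
2 | 4-bromo-1,2-bis(prop-2-enyloxy)benzene | C=CCOc1ccc(Br)cc1OCC=C | intermediate
3 | 4-bromo-3,6-di(prop-2-enyl)benzene-1,2-diol | Oc1c(CC=C)cc(Br)c(CC=C)c1O | intermediate
4 | 1-bromo-3,4-bis(methoxymethoxy)-2,5-di(prop-2-enyl)benzene | Brc1cc(CC=C)c(OCOC)c(OCOC)c1CC=C | intermediate
5 | 1-bromo-3,4-bis(methoxymethoxy)-2,5-bis(3-methylbut-2-enyl)benzene | Brc1cc(CC=C(C)C)c(OCOC)c(OCOC)c1CC=C(C)C | intermediate
6 | [3,4-bis(methoxymethoxy)-2,5-bis(3-methylbut-2-enyl)phenyl]lithium | [Li]c1cc(CC=C(C)C)c(OCOC)c(OCOC)c1CC=C(C)C | intermediate (not isolated)
7 | 1-iodo-3,4-bis(methoxymethoxy)-2,5-bis(3-methylbut-2-enyl)benzene | Ic1cc(CC=C(C)C)c(OCOC)c(OCOC)c1CC=C(C)C | intermediate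
8 | 2,4-dihydroxybenzaldehyde | O=Cc1ccc(O)cc1O | starting material
9 | 2-hydroxy-4-(methoxymethoxy)benzaldehyde | O=Cc1ccc(OCOC)cc1O | intermediate
10 | 4-(methoxymethoxy)-2-(triisopropylsilyloxy)benzaldehyde | O=Cc1ccc(OCOC)cc1O[Si](C(C)C)(C(C)C)C(C)C | intermediate
11 | 1-ethenyl-4-(methoxymethoxy)-2-(triisopropylsilyloxy)benzene | C=Cc1ccc(OCOC)cc1O[Si](C(C)C)(C(C)C)C(C)C | intermediate
12 | carbon monoxide | [C-]#[O+] | starting material
13 | 9-{2-[4-(methoxymethoxy)-2-(triisopropylsilyloxy)phenyl]ethyl}-9-borabicyclo[3.3.1]nonane | C(Cc1ccc(OCOC)cc1O[Si](C(C)C)(C(C)C)C(C)C)B1C2CCCC1CCC2 | intermediate (not isolated)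
14 | 1-[3,4-bis(methoxymethoxy)-2,5-bis(3-methylbut-2-enyl)phenyl]-3-[4-(methoxymethoxy)-2-(triisopropylsilyloxy)phenyl]propan-1-one | CC(C)=CCc1cc(C(=O)CCc2ccc(OCOC)cc2O[Si](C(C)C)(C(C)C)C(C)C)c(CC=C(C)C)c(OCOC)c1OCOC | intermediate
15 | (1R)-1-[3,4-bis(methoxymethoxy)-2,5-bis(3-methylbut-2-enyl)phenyl]-3-[4-(methoxymethoxy)-2-(triisopropylsilyloxy)phenyl]propan-1-ol | CC(C)=CCc1cc([C@H](O)CCc2ccc(OCOC)cc2O[Si](C(C)C)(C(C)C)C(C)C)c(CC=C(C)C)c(OCOC)c1OCOC | intermediate
16 | 2-{(3R)-3-[3,4-bis(methoxymethoxy)-2,5-bis(3-methylbut-2-enyl)phenyl]-3-hydroxypropyl}-5-(methoxymethoxy)phenol | CC(C)=CCc1cc([C@H](O)CCc2ccc(OCOC)cc2O)c(CC=C(C)C)c(OCOC)c1OCOC | intermediate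
17 | (2S)-2-[3,4-bis(methoxymethoxy)-2,5-bis(3-methylbut-2-enyl)phenyl]-7-(methoxymethoxy)-3,4-dihydro-2H-chromene | CC(C)=CCc1cc([C@@H]2CCc3ccc(OCOC)cc3O2)c(CC=C(C)C)c(OCOC)c1OCOC | intermediate
18 | kazinol A, 4-[(2S)-7-hydroxy-3,4-dihydro-2H-chromen-2-yl]-3,6-bis(3-methylbut-2-enyl)benzene-1,2-diol | CC(C)=CCc1cc([C@@H]2CCc3ccc(O)cc3O2)c(CC=C(C)C)c(O)c1O | target

## Step count and least certain steps

Total: 13 steps. Longest linear sequence: 10 steps (steps 1 to 5, then 9 to 13). The ring A branch (steps 6 to 8) joins at step 9.

**Key step (step 9).** The likely failures are direct coupling without CO uptake, slow oxidative addition at the crowded iodide under CO, β-hydride elimination in the acyl(alkyl)palladium intermediate, and insertion of the C2' prenyl alkene into the aroyl–palladium bond. The fallback dispenses with CO and palladium, sets out from 5 (through 6) and from 10, and returns at 14. Aldehyde 10 would be treated with N-methoxy-N-methyl-2-(triphenylphosphoranylidene)acetamide (toluene, 80 °C) to give (E)-N-methoxy-N-methyl-3-[4-(methoxymethoxy)-2-(triisopropylsilyloxy)phenyl]prop-2-enamide F1. Hydrogenation (H2, Pd/C, EtOAc), harmless here because no prenyl group is present, would give N-methoxy-N-methyl-3-[4-(methoxymethoxy)-2-(triisopropylsilyloxy)phenyl]propanamide F2. Aryllithium 6, made from 5 with n-BuLi at –78 °C, would add to F2 and give 14 on hydrolysis of the chelated adduct; C2 then comes from the amide carbonyl.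

**Step 4.** The ruthenium catalyst may move an allyl double bond into conjugation with the ring, and exchange may stop after one of the two sites, leaving mixtures that are hard to separate. The fallback installs the prenyl groups directly by rearrangement, sets out from 1 and returns at 5. Compound 1 and 3-chloro-3-methylbut-1-yne (CuCl2·2H2O cat., DBU, MeCN, 0 °C) would give 4-bromo-1,2-bis(2-methylbut-3-yn-2-yloxy)benzene F3. Semi-hydrogenation (H2, Pb-poisoned Pd/CaCO3, quinoline) would give 4-bromo-1,2-bis(2-methylbut-3-en-2-yloxy)benzene F4. A double aromatic Claisen rearrangement (Eu(fod)3, CHCl3, 60 °C) would give 4-bromo-3,6-bis(3-methylbut-2-enyl)benzene-1,2-diol F5, and MOMCl/i-Pr2NEt would then give 5.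

**Step 10.** Facial discrimination may be poor, because the ortho-substituted aryl group is twisted and the other substituent is a long flexible chain; borane may also hydroborate the prenyl groups. The fallback uses no borane, sets out from 14 and returns at 15: asymmetric transfer hydrogenation with RuCl(p-cymene)[(R,R)-TsDPEN] in HCO2H/Et3N at rt, where a ruthenium hydride and the ligand N–H deliver hydrogen to the same carbonyl face and alkenes are not touched. This fallback makes no compound outside the list (F0).

**Step 12.** The activated benzylic oxyphosphonium ion, para to an alkoxy group and hindered by the C2' prenyl group, may ionise before displacement, which would erode the configuration at C2 or lead to elimination. The fallback closes ring C with retention by aryl C–O coupling, so the carbinol C–O bond is never broken; it sets out from 7 and returns at 17. Commercial 2-bromo-4-hydroxybenzaldehyde F6 would be protected (MOMCl, i-Pr2NEt) as 2-bromo-4-(methoxymethoxy)benzaldehyde F7 and methylenated (Ph3PCH3Br, KOt-Bu) to 2-bromo-1-ethenyl-4-(methoxymethoxy)benzene F8. Hydroboration with 9-BBN-H would give 9-{2-[2-bromo-4-(methoxymethoxy)phenyl]ethyl}-9-borabicyclo[3.3.1]nonane F9. Carbonylative coupling of F9 with 7 and 12 under the step 9 conditions, where the aryl bromide should stay intact beside the iodide, would give 1-[3,4-bis(methoxymethoxy)-2,5-bis(3-methylbut-2-enyl)phenyl]-3-[2-bromo-4-(methoxymethoxy)phenyl]propan-1-one F10. Reduction with the (R)-configured CBS catalyst would give (1S)-1-[3,4-bis(methoxymethoxy)-2,5-bis(3-methylbut-2-enyl)phenyl]-3-[2-bromo-4-(methoxymethoxy)phenyl]propan-1-ol F11. An intramolecular Buchwald–Hartwig etherification (Pd(OAc)2, 2-(di-tert-butylphosphino)-1,1'-binaphthyl, Cs2CO3, toluene, 80 °C) would then give 17.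

**Step 13.** The acid may add a freed phenol to its ortho prenyl alkene (chroman formation), add methanol to the alkenes, or open the C2–O1 bond once the C4' hydroxyl is free. The fallback avoids Brønsted acid, sets out from 17 and returns at 18. TMSOTf with 2,2'-bipyridyl (CH2Cl2, 0 °C) would exchange each aryl acetal for a silyl ether through a pyridinium intermediate and give kazinol A tris(trimethylsilyl) ether F12, which water would hydrolyse to 18 at neutral pH.

## Further compounds

F1 | step 9 | (E)-N-methoxy-N-methyl-3-[4-(methoxymethoxy)-2-(triisopropylsilyloxy)phenyl]prop-2-enamide | CON(C)C(=O)/C=C/c1ccc(OCOC)cc1O[Si](C(C)C)(C(C)C)C(C)C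
F2 | step 9 | N-methoxy-N-methyl-3-[4-(methoxymethoxy)-2-(triisopropylsilyloxy)phenyl]propanamide | CON(C)C(=O)CCc1ccc(OCOC)cc1O[Si](C(C)C)(C(C)C)C(C)C
F3 | step 4 | 4-bromo-1,2-bis(2-methylbut-3-yn-2-yloxy)benzene | C#CC(C)(C)Oc1ccc(Br)cc1OC(C)(C)C#C
F4 | step 4 | 4-bromo-1,2-bis(2-methylbut-3-en-2-yloxy)benzene | C=CC(C)(C)Oc1ccc(Br)cc1OC(C)(C)C=C
F5 | step 4 | 4-bromo-3,6-bis(3-methylbut-2-enyl)benzene-1,2-diol | Oc1c(CC=C(C)C)cc(Br)c(CC=C(C)C)c1O
F0 | step 10 | none | none
F6 | step 12 | 2-bromo-4-hydroxybenzaldehyde | O=Cc1ccc(O)cc1Br
F7 | step 12 | 2-bromo-4-(methoxymethoxy)benzaldehyde | O=Cc1ccc(OCOC)cc1Br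
F8 | step 12 | 2-bromo-1-ethenyl-4-(methoxymethoxy)benzene | C=Cc1ccc(OCOC)cc1Br
F9 | step 12 | 9-{2-[2-bromo-4-(methoxymethoxy)phenyl]ethyl}-9-borabicyclo[3.3.1]nonane | COCOc1ccc(CCB2C3CCCC2CCC3)c(Br)c1
F10 | step 12 | 1-[3,4-bis(methoxymethoxy)-2,5-bis(3-methylbut-2-enyl)phenyl]-3-[2-bromo-4-(methoxymethoxy)phenyl]propan-1-one | CC(C)=CCc1cc(C(=O)CCc2ccc(OCOC)cc2Br)c(CC=C(C)C)c(OCOC)c1OCOC
F11 | step 12 | (1S)-1-[3,4-bis(methoxymethoxy)-2,5-bis(3-methylbut-2-enyl)phenyl]-3-[2-bromo-4-(methoxymethoxy)phenyl]propan-1-ol | CC(C)=CCc1cc([C@@H](O)CCc2ccc(OCOC)cc2Br)c(CC=C(C)C)c(OCOC)c1OCOC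
F12 | step 13 | kazinol A tris(trimethylsilyl) ether, (2S)-2-[3,4-bis(trimethylsilyloxy)-2,5-bis(3-methylbut-2-enyl)phenyl]-7-(trimethylsilyloxy)-3,4-dihydro-2H-chromene | CC(C)=CCc1cc([C@@H]2CCc3ccc(O[Si](C)(C)C)cc3O2)c(CC=C(C)C)c(O[Si](C)(C)C)c1O[Si](C)(C)C
A1 | alternative 1 | resorcinol (benzene-1,3-diol) | Oc1cccc(O)c1
A2 | alternative 1 | 1-[3,4-bis(benzyloxy)phenyl]prop-2-yn-1-one | C#CC(=O)c1ccc(OCc2ccccc2)c(OCc2ccccc2)c1
A3 | alternative 1 | 3',4'-bis(benzyloxy)-7-hydroxyflavylium hexafluorophosphate | Oc1ccc2ccc(-c3ccc(OCc4ccccc4)c(OCc4ccccc4)c3)[o+]c2c1.F[P-](F)(F)(F)(F)F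
A4 | alternative 2 | (5Z,7Z)-6,7-bis(tert-butyldimethylsilyloxy)-2,11-dimethyldodeca-2,5,7,10-tetraene | CC(C)=CC/C=C(O[Si](C)(C)C(C)(C)C)/C(O[Si](C)(C)C(C)(C)C)=C/CC=C(C)C
A5 | alternative 2 | 5-[2-bromo-4-(tert-butyldimethylsilyloxy)phenyl]pent-1-yn-3-one | C#CC(=O)CCc1ccc(O[Si](C)(C)C(C)(C)C)cc1Br
A6 | alternative 2 | 1-[3,4-bis(tert-butyldimethylsilyloxy)-2,5-bis(3-methylbut-2-enyl)phenyl]-3-[2-bromo-4-(tert-butyldimethylsilyloxy)phenyl]propan-1-one | CC(C)=CCc1cc(C(=O)CCc2ccc(O[Si](C)(C)C(C)(C)C)cc2Br)c(CC=C(C)C)c(O[Si](C)(C)C(C)(C)C)c1O[Si](C)(C)C(C)(C)C
A7 | alternative 3 | (2S)-2-[3,4-bis(2-methylbut-3-en-2-yloxy)phenyl]-7-(tert-butyldimethylsilyloxy)-3,4-dihydro-2H-chromene | C=CC(C)(C)Oc1ccc([C@@H]2CCc3ccc(O[Si](C)(C)C(C)(C)C)cc3O2)cc1OC(C)(C)C=C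
A8 | alternative 3 | (S)-kazinol A 7-(tert-butyldimethylsilyl) ether | CC(C)=CCc1cc([C@@H]2CCc3ccc(O[Si](C)(C)C(C)(C)C)cc3O2)c(CC=C(C)C)c(O)c1O
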